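Late in its run the north-east flask has levelled off, with the target read at 10.5 % after 15.0 min and 11.2 % after 25.0 min, while the west flask has passed 26.1 % and is still climbing. So I doubt that the north-east stop is an equilibrium, and I suspect that the enzyme has been killed.

| setting | north-east | west | flask |
|---|---|---|---|
| starting material | 0.10 M | 0.10 M | 0.10 M |
| second substrate | 1 equiv | 1 equiv | 1.00 equiv |
| free enzyme | 5.9 × 10⁻⁴ mol% | 0.0012 mol% | 5.9 × 10⁻⁴ mol% |
| impurity | 0.62 µM | 0.62 µM | 0.62 µM |
| temperature | 20 °C | 15 °C | 20 °C |
| remark | the very flask that is asked about, followed so far | run made earlier |  |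
| time |  |  | 40 min |

north-east run (percent of the starting material charged)

| time / min | target / % | starting material / % |
|---|---|---|
| 2.00 | 7.8 | 92.0 |
| 3.00 | 8.5 | 90.0 |
| 4.00 | 9.2 | 90.7 |
| 6.00 | 9.5 | 90.2 |
| 10.0 | 8.9 | 89.0 |
| 15.0 | 10.5 | 90.4 |
| 25.0 | 11.2 | 89.4 |

west run (percent of the starting material charged)

| time / s | target / % | starting material / % |
|---|---|---|
| 10.0 | 4.2 | 95.8 |
| 12.0 | 4.4 | 95.1 |
| 20.0 | 7.3 | 93.2 |
| 25.0 | 9.9 | 91.2 |
| 40.0 | 12.4 | 87.1 |
| 60.0 | 17.4 | 82.2 |
| 90.0 | 26.1 | 74.9 |

(scatter of a reading: 0.5 percentage points)

- removed target is counted in
- what was read earlier has a scatter of 0.5 percentage points, one standard deviation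
- additions bring no volume worth counting

- epsilon: at 40 min raise the temperature by 10 K, then wait 20 min
- beta: change nothing and wait 20 min more
- eta: at 40 min add free enzyme, 100 % of the amount charged, then wait 20 min
- zeta: at 40 min take out 90 % of the target then present, then wait 20 min

- target, in percent of the starting material first charged, at 40 min
- what to do for the largest gain in target; "none" if nothing gains more than 2 percentage points (epsilon / beta / eta / zeta / none)
- target present, with what was taken out counted in, in percent of the starting material first charged, after eta
- target present, with what was taken out counted in, in percent of the starting material first charged, after zeta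

Compare the charges. The north-east flask holds 0.590 µM of enzyme against 0.62 µM of impurity, so if each impurity molecule kills one enzyme for good, the impurity outnumbers the enzyme, and on that count 0.0300 µM of impurity stays over. The west flask holds 1.20 µM, so on the same count 0.580 µM of enzyme survives to carry its steady line.

Now divide two rates. I assume that target forms in proportion to live enzyme, and that killing goes with live enzyme times impurity Y. In the ratio, time and enzyme cancel, so target made per impurity used is ρ/Y, with ρ a constant of the flask, and adding this up gives target = ρ ln(Y at start / Y at end). The same sum gives the west flask's target above its steady line, traced back to time zero, as ρ ln(enzyme charged / enzyme surviving).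

Two west readings put that excess at 1.44 %. With a logarithm of 0.727, ρ is 1.98 %, and the north-east logarithm of 3.03 then gives 6.00 %.

That link is weak: the excess is a difference of readings, each uncertain by 0.5 percentage points, taken in a cooler flask. So I reforge it from the north-east flask itself, whose last four readings average 10.0 %. This makes the kill yield, ρ, the target made per unit of that logarithm, read here as 3.31 %.

I commit to 10.0 % at 40 min, and to the same after waiting, heating or taking target out, since impurity exceeds enzyme. On the same count a second dose leaves 0.560 µM alive, close to the west survivors. At the west pace, read in a cooler flask, a whole charge needs 6.08 min, less than the 20 min on offer, so I expect eta to carry the target far up, though the equilibrium is unread.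

The forecast gives 10.6 % now, eta as best, 90 % after eta and 10.7 % after zeta, saying “So the enzyme has died.”

The flask gives 10.1 %, and eta is best, reaching 94.1 %, while zeta stays at 10.1 %.

    complex A → free enzyme + target (k = 3850 /s, Ea = 47.0 kJ/mol)
    free enzyme → unfolded enzyme (k = 1.25 × 10⁻⁴ /s, Ea = 214 kJ/mol)
    target + complex A → spent catalyst A (k = 0.452 /M/s, Ea = 50.0 kJ/mol)
    starting material + free enzyme ⇌ complex A (K = 23.0 /M, k = 1.14 × 10⁶ /M/s, Ea = 12.0 kJ/mol, ΔH = −39.0 kJ/mol)
    complex B → free enzyme + second product (k = 446 /s, Ea = 51.0 kJ/mol)
    free enzyme + impurity → spent catalyst B (k = 2.20 × 10⁶ /M/s, Ea = 11.0 kJ/mol)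
    second substrate + free enzyme ⇌ complex B (K = 190 /M, k = 1.08 × 10⁵ /M/s, Ea = 30.0 kJ/mol, ΔH = −22.0 kJ/mol)
    (constants at 20 °C)

At 40.0 min the flask holds 0 % free enzyme and 99.0 % spent catalyst B, with 5.8 % of its impurity left, and ρ with that remainder gives 9.42 % of target. Take the neighbour charged with 2.5 × 10⁻⁶ M of impurity and the same enzyme: ρ ln(Y at start / Y at end) gives 0.891 %. That neighbour gives 1.00 % of target, with 99.0 % of its starting material still there.

The numbers in the tables stem from a simulated flask for substances that don't exist.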